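The length I am asked for is a ratio, monomer in chains over chains begun, and since the earlier runs show the top of that ratio but not the bottom, I keep my books on the bottom. On the candidate steps, each mole of pre-initiator charged stands as pre-initiator, as initiator, or as a living end that has begun a chain.

the same everywhere: free monomer 0.31 M
- Thursday's: pre-initiator 0.38 mM; run made earlier
- Monday's: pre-initiator 0.69 mM; run made earlier
- teal: pre-initiator 0.62 mM; time 15 min
- grey: pre-initiator 0.20 mM; time 15 min

- Thursday's (time / min: monomer in chains / %): 2.50: 2.8; 5.00: 7.5; 8.00: 16.4; 10.0: 24.5
- Monday's (time / min: monomer in chains / %): 0.833: 0; 2.00: 3.0; 5.00: 11.6; 10.0: 33.3

(readings scatter by 1 percentage point)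

- the average divides the monomer in chains by the number of chains begun, living and dead together
- candidate steps: free monomer + initiator -> living end + monomer in chains; monomer in chains + living end -> free monomer + living end; pre-initiator <-> initiator; free monomer + living end -> monomer in chains + living end
- the earlier runs do not show the number of chains; that part of a forecast is a guess

- which of the two ends with the longer chains by the average number of monomer units in a chain (chains begun, living or dead) ("neither" if they lie within 10 %) (teal / grey / neither)
- average number of monomer units in a chain (chains begun, living or dead) at the end, teal
- average number of monomer units in a chain (chains begun, living or dead) at the end, grey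

Thursday's run takes up monomer at 0.0126 M min⁻¹ between 8.00 min and 10.0 min, and that line, drawn back from its last reading, meets zero at an induction time τ of 3.95 min, a reading that carries the scatter. I take chains to start first-order with this τ at any charge, so that the share of a charge started by time t is one minus exp(−t/τ), which at 15 min gives 97.8 %, and this started share is what I carry. Teal's ledger then reads 0.606 mM as living ends and 0.0139 mM still as pre-initiator and initiator, and the books close on its 0.62 mM.

For the top, grey's charge is lower than Thursday's, so I scale Thursday's slope down by charge and run it from τ to 15 min, which puts 0.0730 M in chains and gives grey a length of 373. Teal can't be had that way, because Thursday's last reading scaled to Monday's charge gives 44.5 %, more than the 33.3 % Monday shows. So I continue Monday's last stretch straight on and scale it by charge, which gives 0.153 M in chains and a length of 253 for teal, so I expect grey to be the longer.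

The forecast also says grey, but at 450 for teal and 1000 for grey, with “perhaps half the pre-initiator has started chains” where my ledger has 97.8 %.

The flask gives grey as the longer, at 404 against 244 for teal, with 23.1 % of the free monomer charged to grey and 42.7 % of that charged to teal in chains at 15.0 min.

    free monomer + initiator → living end + monomer in chains (k = 0.0635 M⁻¹ s⁻¹)
    monomer in chains + living end → free monomer + living end, rate k2*[living end] as long as [monomer in chains] is above zero (k = 0.914 s⁻¹)
    pre-initiator ⇌ initiator (K = 1.40, k = 0.00298 s⁻¹)
    free monomer + living end → monomer in chains + living end, rate k4*[living end]*[free monomer] (k = 5.95 M⁻¹ s⁻¹)

With the started share 97.8 % under them, those amounts give 219 for teal and 367 for grey. Grey's own ledger at 15.0 min holds 88.8 % of its charge as living end, 1.84 % as initiator and 9.32 % as pre-initiator.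

The data were computed for an exercise; the scatter is artificial.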